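**Retrosynthetic overview**
1. Target 13 comes from its O-silyl ether 12 by desilylation. Locants used below: monoterpene carbons C1–C8 as in linalool (C3 = carbinol carbon, C7 = hydroperoxy carbon); Cs = the ring CH of trione 3 that becomes the spiro carbon.
2. Key disconnections, all opened in one flask: C8–Cs (spiro cyclohexane), C2–C6 (cyclopentane) and C1–Cs. This leads back to the acyclic aldehyde 9 and the dearomatised diprenyl acylphloroglucinol 3.
3. Enabling feature: the formyl carbon C1 of 9 is a traceless handle. As the enamine it makes C2 nucleophilic towards the C6–C7–C8 allyl unit (cyclopentane); it then becomes the C1 methylene on Cs. This places the oxidisable Cs–H of the β-triketone ring five atoms from the alkene carbon C8, so the Cs radical closes the cyclohexane 6-endo and C7 takes up O2.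
4. 9 comes from (R)-linalool (source of C3) by Riley oxidation, carbonate formation, silylation, hydroboration–oxidation and Dess–Martin oxidation; 3 comes from 2,4,6-trihydroxyacetophenone by double C-prenylation.
5. Order of ring formation: trione ring (from the arene, step 1), then cyclopentane, then spiro cyclohexane (both in step 7).

Key step: step 7

Remark: all trione compounds are drawn as one enol tautomer of a rapidly equilibrating set, and commercial (R)-(−)-linalool of high enantiomeric purity is assumed.

**Step 1**
Reactants: 1 2,4,6-trihydroxyacetophenone; 2 prenyl bromide (1-bromo-3-methylbut-2-ene)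
Product: 3 2-acetyl-3,5-dihydroxy-4,4-bis(3-methylbut-2-en-1-yl)cyclohexa-2,5-dien-1-one
Conditions: 2 (2.1 equiv), KOH (aq.), 0 °C to rt
Reagents that add atoms: none
Why: Double C-alkylation of the phloroglucinolate at one ring carbon (alkylative dearomatisation) is the standard entry to geminally diprenylated acylphloroglucinols and creates no stereocentre.

**Step 2**
Reactants: 4 (R)-(−)-linalool
Product: 5 (2E,6R)-2,6-dimethylocta-2,7-diene-1,6-diol
Conditions: SeO2 (0.2 equiv), t-BuOOH (2 equiv), CH2Cl2, rt
Reagents that add atoms: selenium dioxide, O=[Se]=O; tert-butyl hydroperoxide, CC(C)(C)OO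
Why: Riley allylic oxidation (ene reaction, then [2,3]-sigmatropic shift) should hydroxylate the (E)-methyl group of the trisubstituted alkene selectively and leave the vinyl group and the C3 stereocentre untouched.

**Step 3**
Reactants: 5 (2E,6R)-2,6-dimethylocta-2,7-diene-1,6-diol
Product: 6 (2E,6R)-6-hydroxy-2,6-dimethylocta-2,7-dien-1-yl methyl carbonate
Conditions: ClCO2Me, pyridine, CH2Cl2, 0 °C
Reagents that add atoms: methyl chloroformate, COC(=O)Cl
Why: Acylation with a chloroformate should discriminate the primary allylic from the tertiary alcohol on steric grounds and installs the leaving group for the later Tsuji–Trost ionisation.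

**Step 4**
Reactants: 6 (2E,6R)-6-hydroxy-2,6-dimethylocta-2,7-dien-1-yl methyl carbonate
Product: 7 (2E,6R)-2,6-dimethyl-6-(triethylsilyloxy)octa-2,7-dien-1-yl methyl carbonate
Conditions: Et3SiOTf, 2,6-lutidine, CH2Cl2, −78 to 0 °C
Reagents that add atoms: triethylsilyl trifluoromethanesulfonate, CC[Si](CC)(CC)OS(=O)(=O)C(F)(F)F
Why: Silyl triflate silylation is reliable for hindered tertiary alcohols; the silyl ether blocks retro-aldol cleavage of the later β-oxy aldehyde and is the bulky group that steers the first ring closure.

**Step 5**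
Reactants: 7 (2E,6R)-2,6-dimethyl-6-(triethylsilyloxy)octa-2,7-dien-1-yl methyl carbonate
Product: 8 (2E,6R)-8-hydroxy-2,6-dimethyl-6-(triethylsilyloxy)oct-2-en-1-yl methyl carbonate
Conditions: 9-BBN, THF, 0 °C to rt; then H2O2 (30 % aq.), NaOAc, 0 °C
Reagents that add atoms: hydrogen peroxide, OO
Why: Anti-Markovnikov hydroboration with the bulky borane 9-BBN should select the monosubstituted vinyl group over the trisubstituted alkene, and the buffered oxidation spares the carbonate; C3 is not touched.

**Step 6**
Reactants: 8 (2E,6R)-8-hydroxy-2,6-dimethyl-6-(triethylsilyloxy)oct-2-en-1-yl methyl carbonate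
Product: 9 (2E,6R)-2,6-dimethyl-8-oxo-6-(triethylsilyloxy)oct-2-en-1-yl methyl carbonate
Conditions: Dess–Martin periodinane, CH2Cl2, 0 °C to rt
Reagents that add atoms: none
Why: Dess–Martin oxidation should give the aldehyde under near-neutral conditions that avoid β-elimination of the silyloxy group.

**Step 7**
Reactants: 9 (2E,6R)-2,6-dimethyl-8-oxo-6-(triethylsilyloxy)oct-2-en-1-yl methyl carbonate; 3 2-acetyl-3,5-dihydroxy-4,4-bis(3-methylbut-2-en-1-yl)cyclohexa-2,5-dien-1-one
Product: 12 triethylsilyl-protected spiro hydroperoxide (O-silyl ether of 13), via cyclopentane carbaldehyde 10 (not isolated), via 2-alkyl trione 11 (not isolated)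
Conditions: pyrrolidine (20 mol %), Pd(PPh3)4 (5 mol %), MeCN, rt, Ar; then 3, Hantzsch ester (1.05 equiv), rt; then AcOH, Mn(OAc)3·2H2O (20 mol %), O2 (1 atm), rt
Reagents that add atoms: dioxygen, O=O
Why: Pyrrolidine turns 9 into its enamine while zerovalent palladium ionises the allylic carbonate (CO2 and methanol leave), the enamine carbon C2 attacks the π-allyl terminus C6 to give 10 (amine/palladium dual-catalytic intramolecular Tsuji–Trost α-allylation of an aldehyde), and the same amine then mediates the Knoevenagel condensation of the formyl carbon C1 with the Cs–H of 3, the alkylidene trione being reduced at once by the Hantzsch ester to 11 (three-component reductive alkylation of a cyclic 1,3-dione). Trivalent manganese next oxidises the enolised β-triketone of 11 to the Cs radical, which adds to C8 of the isopropenyl group, the tertiary C7 radical is trapped by O2, and the peroxyl radical takes a hydrogen atom from the enol of another molecule of 11 (Mn(OAc)3/O2 peroxidative radical cyclisation of 1,3-dicarbonyl compounds). The cyclopentane closes 5-exo-trig with the enamine double bond outside the forming ring, and the spiro cyclohexane closes 6-endo-trig onto the 1,1-disubstituted alkene. In the cyclopentane C3 is taken from (R)-linalool, the bulky π-allylpalladium unit should close on the face anti to the triethylsilyloxy group (isopropenyl cis to the C3 methyl group), and the epimerisable formyl-bearing C2 should settle trans to both the isopropenyl and the methyl group. In the spiro ring a chair-like transition state with both cyclopentane bonds equatorial gives the trans ring fusion, the carbonyl arm flanked by the geminal prenyl groups should sit equatorial at Cs so that the arm next to the acetyl-bearing carbon is axial, and O2 should approach the C7 radical anti to this axial arm, which gives the equatorial hydroperoxide. The step needs the 6-endo closure to outrun direct oxygenation of the Cs radical and its 5-exo attack on a geminal prenyl group, which the unstrained chair, the electron-rich disubstituted alkene held gauche on the trans-cyclopentane and a low stationary O2 concentration should secure, and it needs chemoselectivity between the three events, secured because only the allylic carbonate ionises, only the alkylidene trione accepts hydride and only the β-triketone C–H is oxidised.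

**Step 8**
Reactants: 12 triethylsilyl-protected spiro hydroperoxide
Product: 13 CNP0149131.1 (target)
Conditions: HF·pyridine, THF, 0 °C to rt
Reagents that add atoms: none
Why: Fluoride-induced cleavage of the tertiary triethylsilyl ether with buffered HF should be compatible with the hydroperoxide, the enolised β-triketone and the alkenes, and touches no stereocentre.

**Compound list**
1 | 2,4,6-trihydroxyacetophenone | CC(=O)c1c(O)cc(O)cc1O | starting material
2 | prenyl bromide (1-bromo-3-methylbut-2-ene) | CC(C)=CCBr | starting material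
3 | 2-acetyl-3,5-dihydroxy-4,4-bis(3-methylbut-2-en-1-yl)cyclohexa-2,5-dien-1-one | CC(=O)C1=C(O)C(CC=C(C)C)(CC=C(C)C)C(O)=CC1=O | intermediate
4 | (R)-(−)-linalool, (3R)-3,7-dimethylocta-1,6-dien-3-ol | C=C[C@](C)(O)CCC=C(C)C | starting material
5 | (2E,6R)-2,6-dimethylocta-2,7-diene-1,6-diol | C=C[C@](C)(O)CC/C=C(\C)CO | intermediate
6 | (2E,6R)-6-hydroxy-2,6-dimethylocta-2,7-dien-1-yl methyl carbonate | C=C[C@](C)(O)CC/C=C(\C)COC(=O)OC | intermediate
7 | (2E,6R)-2,6-dimethyl-6-(triethylsilyloxy)octa-2,7-dien-1-yl methyl carbonate | C=C[C@](C)(O[Si](CC)(CC)CC)CC/C=C(\C)COC(=O)OC | intermediate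
8 | (2E,6R)-8-hydroxy-2,6-dimethyl-6-(triethylsilyloxy)oct-2-en-1-yl methyl carbonate | OCC[C@](C)(O[Si](CC)(CC)CC)CC/C=C(\C)COC(=O)OC | intermediate
9 | (2E,6R)-2,6-dimethyl-8-oxo-6-(triethylsilyloxy)oct-2-en-1-yl methyl carbonate | O=CC[C@](C)(O[Si](CC)(CC)CC)CC/C=C(\C)COC(=O)OC | intermediate
10 | (1S,2R,5R)-2-methyl-5-(prop-1-en-2-yl)-2-(triethylsilyloxy)cyclopentane-1-carbaldehyde (formyl cis to the silyloxy group, trans to the isopropenyl group) | O=C[C@H]1[C@@H](CC[C@@]1(C)O[Si](CC)(CC)CC)C(C)=C | intermediate
11 | 2-acetyl-3,5-dihydroxy-6-{[(1S,2R,5R)-2-methyl-5-(prop-1-en-2-yl)-2-(triethylsilyloxy)cyclopentyl]methyl}-4,4-bis(3-methylbut-2-en-1-yl)cyclohexa-2,5-dien-1-one | CC(=O)C1=C(O)C(CC=C(C)C)(CC=C(C)C)C(O)=C(C[C@H]2[C@@H](CC[C@@]2(C)O[Si](CC)(CC)CC)C(C)=C)C1=O | intermediate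
12 | (1S,3'R,3a'S,7'R,7a'R)-3-acetyl-7'-hydroperoxy-4-hydroxy-3',7'-dimethyl-5,5-bis(3-methylbut-2-en-1-yl)-3'-(triethylsilyloxy)octahydrospiro[cyclohexane-1,5'-inden]-3-ene-2,6-dione (trans-fused hydrindane) | CC(=O)C1=C(O)C(CC=C(C)C)(CC=C(C)C)C(=O)[C@@]2(C[C@H]3[C@@H](CC[C@@]3(C)O[Si](CC)(CC)CC)[C@](C)(OO)C2)C1=O | intermediate
13 | CNP0149131.1, (1S,3'R,3a'S,7'R,7a'R)-3-acetyl-7'-hydroperoxy-3',4-dihydroxy-3',7'-dimethyl-5,5-bis(3-methylbut-2-en-1-yl)octahydrospiro[cyclohexane-1,5'-inden]-3-ene-2,6-dione | CC(=O)C1=C(O)C(CC=C(C)C)(CC=C(C)C)C(=O)[C@@]2(C[C@H]3[C@@H](CC[C@@]3(C)O)[C@](C)(OO)C2)C1=O | target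

**Totals**
Total step count: 8. Longest linear sequence: 7 steps (4 to 13, steps 2–8); step 1 is a one-step branch.

**Steps most likely to fail**

Step 7. What may go wrong: the three catalytic cycles may interfere in one flask (triphenylphosphine reducing the hydroperoxide, the dihydropyridine breaking the radical chain), the silyloxy group may β-eliminate from the enamine, and the kinetically controlled palladium–allyl ring closure may show poor facial selectivity at C6. The fallback changes the order of bond formation and puts the first ring closure under thermodynamic control. It sets out from 9 and 3. Knoevenagel condensation (ethylenediammonium diacetate, CH2Cl2) followed by tautomerisation should give the conjugated dienol 2-acetyl-3,5-dihydroxy-6-[(1E,3R,6E)-8-(methoxycarbonyloxy)-3,7-dimethyl-3-(triethylsilyloxy)octa-1,6-dien-1-yl]-4,4-bis(3-methylbut-2-en-1-yl)cyclohexa-2,5-dien-1-one F1. Pd(PPh3)4 then ionises the carbonate, and the vinylogous carbon C2 of the dienolate attacks C6 (5-exo Tsuji–Trost alkylation by a stabilised carbon nucleophile; it is reversible, so the all-trans cyclopentane should accumulate) to give the cyclised alkylidene trione F2. F2 is reduced in the same flask by the Hantzsch ester to 11, where the route is rejoined; 11 is isolated and cyclised in a separate flask with Mn(OAc)3 and O2 to 12.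

Step 1. What may go wrong: poor control of C- versus O-alkylation and of the degree of alkylation. The fallback sets out from 1. Allylation with allyl bromide (K2CO3, acetone; O-allyl by-products are funnelled to C-allyl compounds by Claisen rearrangement on heating) should give 2-acetyl-3,5-dihydroxy-4,4-di(prop-2-en-1-yl)cyclohexa-2,5-dien-1-one F3. Cross-metathesis of both allyl groups with 2-methyl-2-butene (second-generation Grubbs catalyst, CH2Cl2, 40 °C) converts them into prenyl groups and returns to the route at 3.

Step 2. What may go wrong: over-oxidation to the enal and attack at other allylic positions, so that conversion to the (E)-allylic alcohol stays low. The fallback builds the allylic alcohol by oxidative cleavage and olefination and sets out from 4. Silylation (Et3SiOTf, 2,6-lutidine) should give (3R)-3,7-dimethyl-3-(triethylsilyloxy)octa-1,6-diene F4. Chemoselective ozonolysis of the more electron-rich trisubstituted alkene (O3, CH2Cl2/MeOH, −78 °C, indicator-controlled, then Me2S) gives (4R)-4-methyl-4-(triethylsilyloxy)hex-5-enal F5. An (E)-selective Wittig reaction with ethyl 2-(triphenylphosphoranylidene)propanoate gives ethyl (2E,6R)-2,6-dimethyl-6-(triethylsilyloxy)octa-2,7-dienoate F6. Reduction with i-Bu2AlH gives (2E,6R)-2,6-dimethyl-6-(triethylsilyloxy)octa-2,7-dien-1-ol F7. Methyl chloroformate and pyridine then give 7, where the route is rejoined (steps 3 and 4 fall away).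

**Further compounds**
F1 | step 7 | 2-acetyl-3,5-dihydroxy-6-[(1E,3R,6E)-8-(methoxycarbonyloxy)-3,7-dimethyl-3-(triethylsilyloxy)octa-1,6-dien-1-yl]-4,4-bis(3-methylbut-2-en-1-yl)cyclohexa-2,5-dien-1-one | CC(=O)C1=C(O)C(CC=C(C)C)(CC=C(C)C)C(O)=C(/C=C/[C@](C)(O[Si](CC)(CC)CC)CC/C=C(\C)COC(=O)OC)C1=O
F2 | step 7 | 2-acetyl-3-hydroxy-6-{[(1S,2R,5R)-2-methyl-5-(prop-1-en-2-yl)-2-(triethylsilyloxy)cyclopentyl]methylidene}-4,4-bis(3-methylbut-2-en-1-yl)cyclohex-2-ene-1,5-dione | CC(=O)C1=C(O)C(CC=C(C)C)(CC=C(C)C)C(=O)C(=C[C@H]2[C@@H](CC[C@@]2(C)O[Si](CC)(CC)CC)C(C)=C)C1=O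
F3 | step 1 | 2-acetyl-3,5-dihydroxy-4,4-di(prop-2-en-1-yl)cyclohexa-2,5-dien-1-one | CC(=O)C1=C(O)C(CC=C)(CC=C)C(O)=CC1=O
F4 | step 2 | (3R)-3,7-dimethyl-3-(triethylsilyloxy)octa-1,6-diene | C=C[C@](C)(O[Si](CC)(CC)CC)CCC=C(C)C
F5 | step 2 | (4R)-4-methyl-4-(triethylsilyloxy)hex-5-enal | C=C[C@](C)(O[Si](CC)(CC)CC)CCC=O
F6 | step 2 | ethyl (2E,6R)-2,6-dimethyl-6-(triethylsilyloxy)octa-2,7-dienoate | C=C[C@](C)(O[Si](CC)(CC)CC)CC/C=C(\C)C(=O)OCC
F7 | step 2 | (2E,6R)-2,6-dimethyl-6-(triethylsilyloxy)octa-2,7-dien-1-ol | C=C[C@](C)(O[Si](CC)(CC)CC)CC/C=C(\C)CO
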